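**Plan**

Locants: bicyclo[3.3.1]nonane core C1–C9 (C1 benzoyl bridgehead, C2–C3–C4 bridge, C5 geranyl bridgehead, C6 CH2, C7 CH, C8 CMe2, C9 ketone bridge); C10 = CH2 on C7, C11 = CH bonded to C3, C12 = CMe2, C13 = CH carrying isopropenyl, C14 = CH2 on C3; endo = on the side of the C2–C3–C4 bridge.
Retrosynthesis: the C3–C11 bond is undone as a 1,2-shift back to C2 (tertiary chlorohydrin with a C2–C11 bond); then C2–C11 and C12–C13 are cut (Prins bicyclization of a bicyclic 3-chloro-3-prenyl trione), then C3–Cl, C3–C14, the C10 side chain (retro-aldol of a cage aldol), C1–C8 with C3–C10 (Michael/aldol) and C5–C6 (dearomatizing alkylation of an acylphloroglucinol).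
Forward: acylphloroglucinol, then quaternary C5, then the C1/C5/C6/C7/C8/C9 ring and cage aldol, then endo C7 prenyl chain, then C3 prenyl, then C3–Cl, then two six-membered rings by Prins bicyclization, then the semipinacol shift that makes the seven-membered ring C3–C4–C5–C6–C7–C10–C11 and the cyclopentane.
Enabling feature: C3 is a quaternary carbon between the C2 and C4 ketones and is the fusion atom of ring C3–C4–C5–C6–C7–C10–C11 and the cyclopentane; its bond to C11 next to the C2 carbonyl is a semipinacol retron, so that ring can be drawn from the eight-membered ring C2–C3–C4–C5–C6–C7–C10–C11 by expelling C2, and the cyclopentane from a cyclohexane.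
Stereochemistry: C5 from asymmetric phase-transfer alkylation; C1 and C7 (endo) from cage formation; C3 from exo-face chlorination; C11 and C13 from the chair-like Prins bicyclization; the shift retains C11 and inverts C3.

Key step: step 13

Remarks on the chemistry:
- The cinchoninium catalyst of step 5 is assumed to give the C5 configuration drawn; if the sense is opposite, the pseudo-enantiomeric cinchonidinium salt is used.
- Enols, metal enolates, enol carbonates and the cyclohexadienone are drawn as one tautomer or regioisomer (C4–O); the C2–O forms converge at the same products.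
- The metal enolate 11 and the alkoxide enolate 12 of step 7 exist only as salts in the flask and are drawn as bromomagnesium salts; with CeCl3 present the oxygen may instead carry a CeCl2 unit, which does not change the outcome.
- The C10 carbinol configuration in 10, 12 and 13 is left open because C10 ends as CH2.

**Route**

Step 1
Reactants: 1 2,3-dimethylbut-3-en-2-ol
Product: 2 2,3-dimethylbut-3-en-2-yl acetate
Conditions: Ac2O, DMAP (cat.), Et3N, CH2Cl2, rt
Reagents that add atoms: acetic anhydride CC(=O)OC(C)=O
Why: DMAP-catalysed O-acylation (esterification) of the tertiary allylic alcohol gives the acetate that later leaves by E1cB elimination; no stereocenter is formed.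

Step 2
Reactants: 2 2,3-dimethylbut-3-en-2-yl acetate
Product: 3 2-methyl-3-methylidene-4-oxobutan-2-yl acetate
Conditions: SeO2, 1,4-dioxane, 80 °C
Reagents that add atoms: selenium dioxide O=[Se]=O
Why: Riley allylic oxidation with SeO2 (ene reaction then [2,3]-sigmatropic shift) can only engage the single allylic CH3 group and in hot dioxane should run through to the 2-substituted acrolein.

Step 3
Reactants: 4 2,4,6-trihydroxybenzophenone (in excess); 5 geranyl bromide
Product: 6 3-geranyl-2,4,6-trihydroxybenzophenone
Conditions: KOH (10 % aq.), 0 °C to rt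
Reagents that add atoms: none
Why: C-alkylation of the phloroglucinolate by the allylic bromide (Friedel–Crafts-type C-allylation under aqueous base) is favoured for this soft ambident anion, and the excess of 4 should hold it at the mono-geranyl stage with the E alkene untouched.

Step 4
Reactants: 6 3-geranyl-2,4,6-trihydroxybenzophenone
Product: 7 3-chloro-5-geranyl-2,4,6-trihydroxybenzophenone
Conditions: NCS (1.0 equiv), THF, −40 °C
Reagents that add atoms: N-chlorosuccinimide O=C1CCC(=O)N1Cl
Why: Electrophilic aromatic chlorination hits the only free ring carbon because the phloroglucinol nucleus is far more nucleophilic toward NCS than the trisubstituted alkenes; the chlorine then blocks this carbon against alkylation and as a Michael donor.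

Step 5
Reactants: 7 3-chloro-5-geranyl-2,4,6-trihydroxybenzophenone; 3 2-methyl-3-methylidene-4-oxobutan-2-yl acetate
Product: 8 dearomatized enal (quaternary C5 carrying geranyl and the 2-formyl-3-methylbut-2-enyl chain)
Conditions: CsOH·H2O, O-allyl-N-(9-anthracenylmethyl)cinchoninium bromide (10 mol %), CH2Cl2, −50 °C
Reagents that add atoms: none
Why: Alkylative dearomatization by Michael addition to the enal and E1cB loss of acetate takes place at the geranyl-bearing carbon because the chlorinated and benzoylated ring carbons are poor nucleophiles, while the chiral ammonium ion pair (asymmetric phase-transfer catalysis) decides which face is alkylated and so sets the quaternary stereocenter C5.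

Step 6
Reactants: 8 dearomatized enal
Product: 10 chloro hydroxy cage aldol (C3–C10 bond), via endo aldehyde 9 (not isolated)
Conditions: conc. HCl, THF, 0 °C to rt
Reagents that add atoms: none
Why: Acid-mediated intramolecular Michael addition of the benzoyl-bearing enol carbon C1 to the protonated enal (the chlorinated C3 being the poorer donor) closes C1–C8, and aldol addition of C3 to the aldehyde then closes the cage; C1 and C7 are dictated by C5 because only the cis-bridged rings can form, and the aldol fixes the C7 substituent endo.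

Step 7
Reactants: 10 chloro hydroxy cage aldol
Product: 13 bis(methyl carbonate) of the ring-opened allylic alcohol, via magnesium enolate 11 (not isolated), via dimagnesium alkoxide 12 (not isolated)
Conditions: (2-methylprop-1-enyl)MgBr, CeCl3, THF, −78 to 0 °C; then ClCO2Me, −78 °C to rt
Reagents that add atoms: (2-methylprop-1-enyl)magnesium bromide CC(C)=C[Mg]Br; methyl chloroformate COC(Cl)=O
Why: Deprotonation of the carbinol by the first equivalent of the reagent triggers a retro-aldol that opens the cage to the endo aldehyde as its chloro-diketone enolate 11, the weakly basic reagent made from the Grignard reagent and CeCl3 traps this aldehyde by 1,2-addition (Grignard-type carbonyl addition) before C7 can epimerize to give the alkoxide enolate 12, and methyl chloroformate then acylates both oxygens.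

Step 8
Reactants: 13 bis(methyl carbonate)
Product: 15 3-chloro enol carrying the endo C7 prenyl group, via enol carbonate 14 (not isolated)
Conditions: Pd(PPh3)4 (5 mol %), Bu3SnH, THF, rt; then K2CO3, MeOH, 0 °C
Reagents that add atoms: none
Why: Palladium-catalysed allylic hydrogenolysis (Tsuji–Trost ionization then hydride transfer from tin) should deliver hydride to the less substituted allyl terminus C10 and keep the trisubstituted prenyl alkene, while the enol carbonate blocks attack of C3 on the allyl complex and is then removed by base-catalysed transesterification.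

Step 9
Reactants: 15 3-chloro enol
Product: 16 C3-unsubstituted enol (1-benzoyl-5-geranyl-4-hydroxy-8,8-dimethyl-7-endo-prenylbicyclo[3.3.1]non-3-ene-2,9-dione)
Conditions: Zn, AcOH, THF, rt
Reagents that add atoms: none
Why: Zinc reduces the 2-chloro-1,3-diketone through its zinc enolate (reductive α-dehalogenation) without touching the isolated alkenes or the hindered ketones and so unmasks C3–H.

Step 10
Reactants: 16 C3-unsubstituted enol; 17 prenyl acetate
Product: 18 3-prenyl enol
Conditions: Pd(PPh3)4 (5 mol %), Et3N, THF, rt
Reagents that add atoms: none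
Why: Tsuji–Trost allylation of the soft diketone enolate occurs at the less hindered terminus of the prenyl–palladium complex, and any O-prenyl ether re-ionizes, so the linear C3-prenyl enol should accumulate.

Step 11
Reactants: 18 3-prenyl enol
Product: 19 3-exo-chloro-3-endo-prenyl trione
Conditions: NCS, CH2Cl2, 0 °C
Reagents that add atoms: N-chlorosuccinimide O=C1CCC(=O)N1Cl
Why: Electrophilic α-chlorination of the enol creates the C3 stereocenter by attack of NCS on the exo face, away from the endo C7 prenyl chain, which leaves chlorine exo and the C3 prenyl group endo.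

Step 12
Reactants: 19 3-exo-chloro-3-endo-prenyl trione
Product: 20 pentacyclic chlorohydrin (C2–OH, C2–C11 and C12–C13 bonds, C3–Cl)
Conditions: Sc(OTf)3 (20 mol %), CH2Cl2, −40 to 0 °C
Reagents that add atoms: none
Why: In this Lewis acid-catalysed Prins bicyclization, scandium chelated between O2 and the benzoyl oxygen activates the C2 ketone for six-membered ring closure by the endo C7 prenyl alkene (the ketone counterpart of the citronellal-to-isopulegol carbonyl-ene closure), the tertiary C12 cation is captured by the endo C3 prenyl alkene in a second six-membered ring closure and loss of a methyl proton gives the isopropenyl group, with C2 and C11 set by endo-face attack and C13 by the equatorial placement of its cationic side chain.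

Step 13
Reactants: 20 pentacyclic chlorohydrin
Product: 21 CNP0110731.1 (target)
Conditions: AgOTf, 2,6-di-tert-butylpyridine, CH2Cl2, 0 °C to rt
Reagents that add atoms: none
Why: Proposed new method: silver ion pulls chloride from C3 while the C2–C11 bond, held antiperiplanar to C3–Cl by the cage, shifts from the carbinol carbon C2 to C3 and the C2 hydroxyl collapses to the ketone, a semipinacol 1,2-shift whose closest known relatives are the halohydrin ring expansion and the quasi-Favorskii (semibenzilic) shift of α-halo ketones; the untested element is the tertiary α-chloro-β-diketone terminus. This one shift contracts the eight-membered ring C2–C3–C4–C5–C6–C7–C10–C11 to the seven-membered ring C3–C4–C5–C6–C7–C10–C11 by expelling C2, contracts the cyclohexane C2–C3–C14–C13–C12–C11 to the cyclopentane C3–C14–C13–C12–C11, and expands the cyclohexane C1–C2–C11–C10–C7–C8 to the second seven-membered ring, each by 1,2-migration and not by a new cyclization. C11 migrates with retention and C3 is inverted, so the endo C14 and exo chlorine of 20 translate into the C3 configuration of the target, while C13 is untouched and the C2 stereocenter is erased. The step needs migration of C11 in preference to three other paths: migration of C1, epoxide closure by O2 and retro-aldol cleavage of the C1–C2 bond. C11 is the only group anti to the leaving chloride (C1 and O2 are gauche), C1 is an electron-poor triacyl-substituted carbon, and the non-basic silver conditions avoid a free alkoxide at C2.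

**Compound list**

1 | 2,3-dimethylbut-3-en-2-ol | CC(=C)C(C)(C)O | starting material
2 | 2,3-dimethylbut-3-en-2-yl acetate | CC(=C)C(C)(C)OC(C)=O | intermediate
3 | 2-methyl-3-methylidene-4-oxobutan-2-yl acetate | C=C(C=O)C(C)(C)OC(C)=O | intermediate
4 | 2,4,6-trihydroxybenzophenone | O=C(c1ccccc1)c1c(O)cc(O)cc1O | starting material
5 | geranyl bromide, (2E)-1-bromo-3,7-dimethylocta-2,6-diene | CC(C)=CCC/C(C)=C/CBr | starting material
6 | 3-geranyl-2,4,6-trihydroxybenzophenone | O=C(c1ccccc1)c1c(O)cc(O)c(C/C=C(\C)CCC=C(C)C)c1O | intermediate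
7 | 3-chloro-5-geranyl-2,4,6-trihydroxybenzophenone | O=C(c1ccccc1)c1c(O)c(Cl)c(O)c(C/C=C(\C)CCC=C(C)C)c1O | intermediate
8 | 2-benzoyl-4-chloro-6-geranyl-3,5-dihydroxy-6-(2-formyl-3-methylbut-2-en-1-yl)cyclohexa-2,4-dien-1-one, quaternary carbon configured as C5 of the target | ClC1=C(O)[C@@](C/C=C(\C)CCC=C(C)C)(CC(C=O)=C(C)C)C(=O)C(C(=O)c2ccccc2)=C1O | intermediate
9 | 1-benzoyl-3-chloro-5-geranyl-4-hydroxy-8,8-dimethyl-2,9-dioxobicyclo[3.3.1]non-3-ene-7-endo-carbaldehyde | ClC1=C(O)[C@@]2(C/C=C(\C)CCC=C(C)C)C[C@@H](C=O)C(C)(C)[C@](C(=O)c3ccccc3)(C2=O)C1=O | intermediate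
10 | cage aldol of 9: C3 (bearing Cl) bonded to C10, C10 = CH(OH) on C7, triketone at C2, C4, C9 | Cl[C@@]12C(=O)[C@@]3(C/C=C(\C)CCC=C(C)C)C[C@@H](C1O)C(C)(C)[C@](C(=O)c4ccccc4)(C3=O)C2=O | intermediate
11 | bromomagnesium enolate of the ring-opened endo aldehyde (O4–MgBr; free aldehyde C10 on C7) | ClC1=C(O[Mg]Br)[C@@]2(C/C=C(\C)CCC=C(C)C)C[C@@H](C=O)C(C)(C)[C@](C(=O)c3ccccc3)(C2=O)C1=O | intermediate
12 | bis(bromomagnesium) salt of the 3-chloro enol with endo C7 1-hydroxy-3-methylbut-2-en-1-yl chain (O4–MgBr and C10–O–MgBr) | ClC1=C(O[Mg]Br)[C@@]2(C/C=C(\C)CCC=C(C)C)C[C@@H](C(O[Mg]Br)C=C(C)C)C(C)(C)[C@](C(=O)c3ccccc3)(C2=O)C1=O | intermediate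
13 | bis(methyl carbonate) of the 3-chloro enol with endo C7 1-hydroxy-3-methylbut-2-en-1-yl chain (enol O4 and C10–O) | ClC1=C(OC(=O)OC)[C@@]2(C/C=C(\C)CCC=C(C)C)C[C@@H](C(OC(=O)OC)C=C(C)C)C(C)(C)[C@](C(=O)c3ccccc3)(C2=O)C1=O | intermediate
14 | 3-chloro enol methyl carbonate with endo C7 prenyl | ClC1=C(OC(=O)OC)[C@@]2(C/C=C(\C)CCC=C(C)C)C[C@@H](CC=C(C)C)C(C)(C)[C@](C(=O)c3ccccc3)(C2=O)C1=O | intermediate
15 | 1-benzoyl-3-chloro-5-geranyl-4-hydroxy-8,8-dimethyl-7-endo-prenylbicyclo[3.3.1]non-3-ene-2,9-dione | ClC1=C(O)[C@@]2(C/C=C(\C)CCC=C(C)C)C[C@@H](CC=C(C)C)C(C)(C)[C@](C(=O)c3ccccc3)(C2=O)C1=O | intermediate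
16 | 1-benzoyl-5-geranyl-4-hydroxy-8,8-dimethyl-7-endo-prenylbicyclo[3.3.1]non-3-ene-2,9-dione | C1=C(O)[C@@]2(C/C=C(\C)CCC=C(C)C)C[C@@H](CC=C(C)C)C(C)(C)[C@](C(=O)c3ccccc3)(C2=O)C1=O | intermediate
17 | prenyl acetate, 3-methylbut-2-en-1-yl acetate | CC(C)=CCOC(C)=O | starting material
18 | 1-benzoyl-5-geranyl-4-hydroxy-8,8-dimethyl-3-prenyl-7-endo-prenylbicyclo[3.3.1]non-3-ene-2,9-dione | CC(C)=CCC1=C(O)[C@@]2(C/C=C(\C)CCC=C(C)C)C[C@@H](CC=C(C)C)C(C)(C)[C@](C(=O)c3ccccc3)(C2=O)C1=O | intermediate
19 | 1-benzoyl-3-exo-chloro-5-geranyl-8,8-dimethyl-3-endo-prenyl-7-endo-prenylbicyclo[3.3.1]nonane-2,4,9-trione | Cl[C@]1(CC=C(C)C)C(=O)[C@@]2(C/C=C(\C)CCC=C(C)C)C[C@@H](CC=C(C)C)C(C)(C)[C@](C(=O)c3ccccc3)(C2=O)C1=O | intermediate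
20 | pentacyclic chlorohydrin: C2 carbinol bonded to C1, C3 and C11; C3 bears Cl and C14; cyclohexane C2–C3–C14–C13–C12–C11 with isopropenyl on C13 | C=C(C)[C@@H]1C[C@@]2(Cl)C(=O)[C@@]4(C/C=C(\C)CCC=C(C)C)C[C@@H](C[C@H]3C1(C)C)C(C)(C)[C@](C(=O)c5ccccc5)(C4=O)[C@]23O | intermediate
21 | CNP0110731.1 | C=C(C)[C@@H]1C[C@@]23C(=O)[C@@]4(C/C=C(\C)CCC=C(C)C)C[C@@H](C[C@H]2C1(C)C)C(C)(C)[C@](C(=O)c1ccccc1)(C4=O)C3=O | target

**Count and risks**

Total step count: 13. Longest linear sequence: 11 steps (4 to 21, steps 3 to 13); steps 1 and 2 make reagent 3 and join at step 5.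

Steps most likely to fail:

Step 13 (bears the label). The C2 carbinol may fragment by retro-aldol cleavage of the C1–C2 bond, or chloride may ionize without migration and end in elimination. The fallback sets out from 18 and comes back at 21. Oxidative radical cyclization of the enol with Mn(OAc)3·2H2O and Cu(OAc)2·H2O in AcOH would generate the C3 radical, close the seven-membered ring by 7-exo attack on the C7 prenyl alkene at C11 and the cyclopentane by 5-exo attack of the C12 radical on the C3 prenyl alkene, and end by copper-mediated oxidative elimination to the isopropenyl group. No compound outside the list is made (F0). Steps 11 to 13 are then not needed.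

Step 12. The prenyl alkene may attack C4 instead of C2 (poor site selectivity, leading to the C11-epimeric series), the cascade may stop by proton loss after the first ring closure, or the Lewis acid may induce fragmentation of the product carbinol. The fallback sets out from 19 and comes back at 21. Copper-catalysed atom-transfer radical cyclization (CuCl, tris(2-pyridylmethyl)amine, 1,2-dichloroethane, 80 °C) would abstract the C3 chlorine, run the same 7-exo/5-exo radical cascade and return chlorine to the side-chain radical to give the 2-chloropropan-2-yl pentacycle F1. Dehydrochlorination (LiBr, Li2CO3, DMF, heat) would then give 21.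

Step 6. The Michael addition may start from the wrong ring carbon, an enol oxygen may close by oxa-Michael addition, or HCl may add to the alkenes. The fallback gives up the chlorine block, sets out from 6 and comes back at 18, so that it takes the place of steps 4 to 10 with no dechlorination and no late prenylation. C-Prenylation of 6 (prenyl bromide, aqueous KOH) would give 3-geranyl-5-prenyl-2,4,6-trihydroxybenzophenone F2. Alkylation with 3 under the conditions of step 5 would give the dearomatized enal alkylated at the geranyl-bearing carbon F3, together with its regioisomer alkylated at the prenyl-bearing carbon F4, which is removed by chromatography. Acid-mediated Michael/aldol closure of F3 as in step 6 would give the 3-prenyl cage aldol F5. Retro-aldol opening, addition of (2-methylprop-1-enyl)MgBr/CeCl3 and the chloroformate quench, as in step 7, would give the bis(methyl carbonate) F6. Hydrogenolysis with Pd(PPh3)4 and Bu3SnH would give the enol carbonate F7, and methanolysis gives 18.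

**Further compounds**

F0 | step 13 | none | none
F1 | step 12 | 2-chloropropan-2-yl analogue of 21 (C13 carries CMe2Cl in place of isopropenyl) | CC(C)(Cl)[C@@H]1C[C@@]23C(=O)[C@@]4(C/C=C(\C)CCC=C(C)C)C[C@@H](C[C@H]2C1(C)C)C(C)(C)[C@](C(=O)c1ccccc1)(C4=O)C3=O
F2 | step 6 | 3-geranyl-5-prenyl-2,4,6-trihydroxybenzophenone | O=C(c1ccccc1)c1c(O)c(CC=C(C)C)c(O)c(C/C=C(\C)CCC=C(C)C)c1O
F3 | step 6 | 2-benzoyl-6-geranyl-3,5-dihydroxy-6-(2-formyl-3-methylbut-2-en-1-yl)-4-prenylcyclohexa-2,4-dien-1-one | CC(C)=CCC1=C(O)[C@@](C/C=C(\C)CCC=C(C)C)(CC(C=O)=C(C)C)C(=O)C(C(=O)c2ccccc2)=C1O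
F4 | step 6 | 2-benzoyl-4-geranyl-3,5-dihydroxy-6-(2-formyl-3-methylbut-2-en-1-yl)-6-prenylcyclohexa-2,4-dien-1-one (configuration not defined) | O=C(c1ccccc1)C1=C(O)C(C/C=C(\C)CCC=C(C)C)=C(O)C(CC=C(C)C)(CC(C=O)=C(C)C)C1=O
F5 | step 6 | cage aldol with C3 prenyl (C3–C10 bond, C10 carbinol) | CC(C)=CC[C@@]12C(=O)[C@@]3(C/C=C(\C)CCC=C(C)C)C[C@@H](C1O)C(C)(C)[C@](C(=O)c4ccccc4)(C3=O)C2=O
F6 | step 6 | bis(methyl carbonate) of the 3-prenyl enol with endo C7 1-hydroxy-3-methylbut-2-en-1-yl chain | CC(C)=CCC1=C(OC(=O)OC)[C@@]2(C/C=C(\C)CCC=C(C)C)C[C@@H](C(OC(=O)OC)C=C(C)C)C(C)(C)[C@](C(=O)c3ccccc3)(C2=O)C1=O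
F7 | step 6 | enol methyl carbonate of 18 | CC(C)=CCC1=C(OC(=O)OC)[C@@]2(C/C=C(\C)CCC=C(C)C)C[C@@H](CC=C(C)C)C(C)(C)[C@](C(=O)c3ccccc3)(C2=O)C1=O
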